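The ochre run, with 51 mM of substrate on 30.6 mM of partner, has lost 32.4 mM of substrate at 60.0 s, more than the partner charged, yet it holds 12.2% of target. So substrate does not leave one for one with partner.

all flasks: partner 30.6 mM; gas 2.7 mM (held)
- grey: substrate 34 mM; the very flask that is asked about, followed so far
- ochre: substrate 51 mM; run made earlier
- flask: substrate 34 mM; time 2.5 min

- grey (time / s: target / %, substrate / %): 10.0: 0.6, 86.4; 15.0: 0, 79.7; 20.0: 0.1, 72.6; 30.0: 3.9, 60.6
- ochre (time / s: target / %, substrate / %): 10.0: 0, 87.5; 15.0: 0.1, 81.4; 30.0: 1.1, 63.9; 60.0: 12.2, 36.4

(each reading ± 0.5 percentage points)

- at the start none of the gas is in solution
- reagent is what gas becomes in solution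

* how much target there is at 2.5 min, in percent of the substrate charged
* concentration of reagent in solution at 80 s, in percent of saturation
* the change that raises the amount of target at 2.5 min, in percent of the substrate charged most ("none" if none brings more than 2 percentage points) (elm / alder / cedar / none)
* amount of target at 2.5 min, in percent of the substrate charged, after alder

- elm: doubling the saturation concentration of gas, all else as stated
- alder: doubling the transfer coefficient of the gas, all else as stated
- cedar: doubling the amount of partner, all else as stated

I build the flask up one process at a time and follow target at 2.5 min. First I take the main step by itself: substrate goes straight to target, first order. The grey reading at 30.0 s gives 0.0167 s⁻¹, so target would stand at 91.8%.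

Then I add the partner, supposing that each target takes up one partner. The balance says that the partner charged equals c(partner) plus c(target) plus whatever holds partner on the way. In this flask partner is the limiting reagent, the smaller charge, so target stays under the ceiling 90.0%, the partner charged divided by the substrate charged. My number drops a little, to that ceiling.

Last I add the hold-up. In grey at 30.0 s, 35.5% of the substrate is gone but is not target, so it sits in something unread. Target in ochre grows by 0.189 mM s⁻¹ between its last two readings. Held from the last grey reading, that rate gives me 70.5%, below the ceiling. Cedar charges 61.2 mM of partner, more than the substrate, so substrate becomes the smaller charge and the ceiling rises to 100% of the substrate charged. I choose cedar.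

The forecast gives 65%, lower than my figure, with reagent at 45% and 75% after alder. It chooses elm, where I choose cedar: “Doubling saturation raises both supply and driving concentration, so elm should beat alder.”

The flask gives 56.6% of target, reagent at 84.1% of saturation at 80 s, and 60.0% after alder.

    substrate + reagent → open intermediate (k = 10.0 L mol⁻¹ s⁻¹)
    reagent + partner → second intermediate (k = 7.00 L mol⁻¹ s⁻¹)
    open intermediate + second intermediate → target (k = 0.930 L mol⁻¹ s⁻¹)
    gas ⇌ reagent, rate k4*(csat - [reagent]) (kL = 0.790 s⁻¹)

The best change is cedar, worth 23 percentage points, more than elm or alder. At 2.50 min the flask still holds 39.6% as open intermediate, and at 25.0 min its target reaches 89.9%, about the same as the ceiling. The neighbour flask with 12 mM of partner has a ceiling of 35.3%, and at 2.50 min it holds 26.3% of target.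

Readings and results are simulated with made-up constants; scatter was added.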